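**Retrosynthetic overview**
1. The C-8 prenyl group goes on last, by ortho C-alkylation of the 7-phenoxide; until then the 7-OH is carried as its benzyl ether.
2. Furan ring (C-2–O bond): oxidative cyclization of a 2'-hydroxyisoflavone, run through the ring B para-quinone. The isoflavone (C-3–C-1' bond and pyranone ring) is made in the same flask from an o-hydroxyaryl enaminone and a chroman-5,8-dione.
3. Both dimethyldihydropyran rings: prenylation, then cyclization of the phenol onto the prenyl group, on the two separate halves. The ring A half comes from 2,4,6-trihydroxyacetophenone with the para oxygen blocked, so the ring must close on the ortho oxygen; the ring B half comes from veratrole.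
4. Order of ring formation: the two dihydropyrans (steps 2 and 5), then the pyranone, then the furan (both in step 7).

Assumption: the target has no stereocentre and no stereogenic double bond, so it is a single achiral compound and no stereocontrol is needed.
Positions in compounds 12–17 use isoflavone numbering (O-1, C-2, C-3, C-4=O, ring A C-5 to C-8, ring B primed).

**Route**

Step 1
Reactants: 1 2,4,6-trihydroxyacetophenone
Product: 2 1-[4-(benzyloxy)-2,6-dihydroxyphenyl]ethanone
Conditions: BnBr (1.0 equiv), K2CO3 (1.1 equiv), DMF, 0 to 25 °C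
Reagents that add atoms: benzyl bromide, BrCc1ccccc1
Why: Williamson etherification goes at the 4-OH, the most acidic phenol and the only one never held in the hydrogen bond to the acetyl group, so one equivalent of benzyl bromide gives the para ether.

Step 2
Reactants: 2 1-[4-(benzyloxy)-2,6-dihydroxyphenyl]ethanone
Product: 4 1-[5-(benzyloxy)-7-hydroxy-2,2-dimethylchroman-8-yl]ethanone, via C-prenyl ketone 3 (not isolated)
Conditions: isoprene (1.2 equiv), Amberlyst-15 (polystyrene-SO3H resin), THF/heptane, 65 °C, sealed tube
Reagents that add atoms: isoprene, C=CC(C)=C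
Why: Friedel–Crafts prenylation at C-3 (equivalent to C-5) is followed by Markovnikov hydroalkoxylation, and because the 4-oxygen is benzylated the tertiary cation can only be captured by the ortho hydroxyl, which places the dihydropyran on the oxygen that becomes O-5 of the target in the same prenylation-then-cyclization order as the biosynthesis.

Step 3
Reactants: 4 1-[5-(benzyloxy)-7-hydroxy-2,2-dimethylchroman-8-yl]ethanone
Product: 5 (E)-1-[5-(benzyloxy)-7-hydroxy-2,2-dimethylchroman-8-yl]-3-(dimethylamino)prop-2-en-1-one
Conditions: DMF-DMA (3 equiv), toluene, 90 °C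
Reagents that add atoms: N,N-dimethylformamide dimethyl acetal, COC(OC)N(C)C
Why: Amide-acetal condensation at the methyl ketone gives the E-enaminone; the only free hydroxyl is chelated to the carbonyl and the benzyl and chroman ethers are inert.

Step 4
Reactants: 6 veratrole (1,2-dimethoxybenzene)
Product: 8 1,2-dimethoxy-3-(3-methylbut-2-en-1-yl)benzene, via 2,3-dimethoxyphenyllithium 7 (not isolated)
Conditions: n-BuLi (1.1 equiv), TMEDA, THF, 0 to 25 °C; then CuBr·SMe2 (10 mol%), prenyl bromide (1.2 equiv), −78 to 25 °C
Reagents that add atoms: prenyl bromide (1-bromo-3-methylbut-2-ene), CC(C)=CCBr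
Why: Directed ortho-metalation of veratrole occurs at C-3 next to a methoxy group, and copper-catalysed SN2 alkylation of the aryllithium with prenyl bromide places the prenyl group ortho to the future catechol oxygen, a position electrophilic prenylation of catechol does not reach cleanly.

Step 5
Reactants: 8 1,2-dimethoxy-3-(3-methylbut-2-en-1-yl)benzene
Product: 10 2,2-dimethylchroman-8-ol, via 3-prenylcatechol 9 (not isolated)
Conditions: BBr3 (2.5 equiv), CH2Cl2, −78 to 0 °C; H2O; then p-TsOH·H2O (10 mol%), toluene, 80 °C
Reagents that add atoms: none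
Why: Lewis-acid ether cleavage frees the catechol, and acid then closes the dihydropyran by Markovnikov hydroalkoxylation onto the only hydroxyl ortho to the prenyl group (any tertiary bromide from HBr addition alkylates the same oxygen), the phenol-onto-prenyl cyclization nature uses for dimethylchromans.

Step 6
Reactants: 10 2,2-dimethylchroman-8-ol
Product: 11 2,2-dimethyl-3,4-dihydro-2H-chromene-5,8-dione
Conditions: ON(SO3K)2 (2.5 equiv), KH2PO4, H2O/acetone, 0 to 25 °C
Reagents that add atoms: potassium nitrosodisulfonate, [K+].[K+].[O]N(S(=O)(=O)[O-])S(=O)(=O)[O-]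
Why: Teuber oxidation: the nitrosodisulfonate radical converts a 2-alkoxyphenol with a free para position (C-5) into the para-quinone.

Step 7
Reactants: 5 (E)-1-[5-(benzyloxy)-7-hydroxy-2,2-dimethylchroman-8-yl]-3-(dimethylamino)prop-2-en-1-one; 11 2,2-dimethyl-3,4-dihydro-2H-chromene-5,8-dione (2.2 equiv, coupling partner and oxidant)
Product: 15 7-O-benzyl-8-desprenyl target (coumaronochromone core complete), via aryl enaminone 12 (not isolated), via isoflavone hydroquinone 13 (not isolated), via isoflavone quinone 14 (not isolated)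
Conditions: 5 added over 2 h to 11 (2.2 equiv), AcOH/CH2Cl2 (1:4), 0 to 25 °C; then CF3CO2H (0.2 equiv), 40 °C
Reagents that add atoms: none
Why: Proposed new method: the enaminone carbon adds to the quinone at C-6, the position beta to the C-8 carbonyl, which is the more electrophilic one because the C-5 carbonyl is a vinylogous ester of the ring oxygen; the alpha-aryl enaminone 12 closes the pyranone through the chelated ring A hydroxyl with loss of dimethylamine, as in isoflavone syntheses from deoxybenzoin enaminones; a second equivalent of 11 oxidises the 2',5'-hydroquinone 13 to quinone 14, as in the Nenitzescu reaction; in protonated 14 the positive charge is delocalised onto C-2 of the chromone, the neighbouring quinone carbonyl oxygen closes the five-membered ring there, and loss of the C-2 proton re-aromatises ring B, which is the biosynthetic oxidative cyclization of a 2'-hydroxyisoflavone to a coumaronochromone run through the quinone without protecting the 5'-OH; the closest known reaction types are the Nenitzescu 5-hydroxybenzofuran synthesis from enaminones and quinones and the Lewis-acid formal [3+2] annulation of quinones with enol ethers or styrenes.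

Step 8
Reactants: 15 7-O-benzyl-8-desprenyl target
Product: 16 8-desprenyl target (free 7-OH)
Conditions: H2 (1 atm), Pd/C (10 wt%), EtOAc/MeOH, 25 °C
Reagents that add atoms: none
Why: Catalytic hydrogenolysis cleaves the benzyl ether; there is no alkene in the molecule at this stage, and the aromatic furan, the pyranone and the chroman ethers are not reduced.

Step 9
Reactants: 16 8-desprenyl target (free 7-OH)
Product: 17 target CNP0081329.0
Conditions: NaOMe (1.05 equiv), MeOH, 0 °C; prenyl bromide (1.5 equiv), 0 to 25 °C
Reagents that add atoms: prenyl bromide (1-bromo-3-methylbut-2-ene), CC(C)=CCBr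
Why: Phenoxide ortho C-alkylation: one equivalent of base ionises only the 7-OH (a vinylogous acid, about three pKa units more acidic than the ring B phenol), methanol hydrogen-bonds the phenoxide oxygen and steers the prenyl cation equivalent to carbon, and C-8 is the only free ortho position; the 7-O-prenyl ether is the expected by-product.

**Compound list**
1 | 2,4,6-trihydroxyacetophenone | CC(=O)c1c(O)cc(O)cc1O | starting material
2 | 1-[4-(benzyloxy)-2,6-dihydroxyphenyl]ethanone | CC(=O)c1c(O)cc(OCc2ccccc2)cc1O | intermediate
3 | 1-[4-(benzyloxy)-2,6-dihydroxy-3-(3-methylbut-2-en-1-yl)phenyl]ethanone | CC(=O)c1c(O)cc(OCc2ccccc2)c(CC=C(C)C)c1O | intermediate (not isolated)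
4 | 1-[5-(benzyloxy)-7-hydroxy-2,2-dimethylchroman-8-yl]ethanone | CC(=O)c1c(O)cc(OCc2ccccc2)c2CCC(C)(C)Oc12 | intermediate
5 | (E)-1-[5-(benzyloxy)-7-hydroxy-2,2-dimethylchroman-8-yl]-3-(dimethylamino)prop-2-en-1-one | CN(C)/C=C/C(=O)c1c(O)cc(OCc2ccccc2)c2CCC(C)(C)Oc12 | intermediate
6 | veratrole (1,2-dimethoxybenzene) | COc1ccccc1OC | starting material
7 | 2,3-dimethoxyphenyllithium | COc1cccc([Li])c1OC | intermediate (not isolated)
8 | 1,2-dimethoxy-3-(3-methylbut-2-en-1-yl)benzene | COc1cccc(CC=C(C)C)c1OC | intermediate
9 | 3-(3-methylbut-2-en-1-yl)benzene-1,2-diol (3-prenylcatechol) | CC(C)=CCc1cccc(O)c1O | intermediate (not isolated)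
10 | 2,2-dimethylchroman-8-ol | CC1(C)CCc2cccc(O)c2O1 | intermediate
11 | 2,2-dimethyl-3,4-dihydro-2H-chromene-5,8-dione | CC1(C)CCC2=C(O1)C(=O)C=CC2=O | intermediate
12 | (E)-1-[5-(benzyloxy)-7-hydroxy-2,2-dimethylchroman-8-yl]-2-(5,8-dihydroxy-2,2-dimethylchroman-6-yl)-3-(dimethylamino)prop-2-en-1-one (geometry drawn as E, of no consequence) | CN(C)/C=C(\c1cc(O)c2OC(C)(C)CCc2c1O)C(=O)c1c(O)cc(OCc2ccccc2)c2CCC(C)(C)Oc12 | intermediate (not isolated)
13 | 7-(benzyloxy)-2',5'-dihydroxyisoflavone with 2,2-dimethyldihydropyran rings fused at 5-O/C-6 and at 4'-O/C-3' | O=c1c(-c2cc(O)c3OC(C)(C)CCc3c2O)coc2cc(OCc3ccccc3)c3CCC(C)(C)Oc3c12 | intermediate (not isolated)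
14 | ring B 2',5'-para-quinone of 13 | O=C1C=C(c2coc3cc(OCc4ccccc4)c4CCC(C)(C)Oc4c3c2=O)C(=O)C2=C1OC(C)(C)CC2 | intermediate (not isolated)
15 | coumaronochromone (isoflavone with an oxygen bridge C-2–O–C-2'): 7-OBn, H at C-8, 5'-OH, dimethyldihydropyran rings at 5-O/C-6 and 4'-O/C-3' | O=c1c2c3cc(O)c4OC(C)(C)CCc4c3oc2oc2cc(OCc3ccccc3)c3CCC(C)(C)Oc3c12 | intermediate
16 | as 15 with free 7-OH (8-desprenyl target) | O=c1c2c3cc(O)c4OC(C)(C)CCc4c3oc2oc2cc(O)c3CCC(C)(C)Oc3c12 | intermediate
17 | target CNP0081329.0: as 16 with a 3-methylbut-2-enyl group at C-8 | CC(C)=CCc1c(O)c2c(c3c(=O)c4c(oc13)oc1c3c(c(O)cc14)OC(C)(C)CC3)OC(C)(C)CC2 | target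

**Totals**
Total steps: 9.
Longest linear sequence: 6 steps (steps 1, 2, 3, 7, 8, 9 from 1; the veratrole branch, steps 4, 5, 6, 7, 8, 9, is equally long).

**Three steps most likely to fail**

Step 7 (union and oxidative furan closure in one flask). The risks are:
- attack at C-7 of the quinone instead of C-6;
- closure of 12 through the ring B hydroxyl to give a 3-aroyl-5-hydroxybenzofuran instead of the isoflavone;
- hydration of 14 at C-2 instead of ring closure.

The fallback sets out from 5 and 11 and comes back to the route at 13. It builds the same 2'-hydroxyisoflavone by cross-coupling and runs the oxidation as separate operations. Enaminone 5 is treated with I2 in MeOH at 25 °C to give the ring A 3-iodochromone F1. Quinone 11 is reduced with Na2S2O4 to 2,2-dimethylchroman-5,8-diol F2 and protected with MOMCl and i-Pr2NEt as the bis(methoxymethyl) ether F3. NBS in MeCN brominates F3 para to the ring oxygen to give the 6-bromide F4. Borylation with B2pin2, Pd(dppf)Cl2 and KOAc in dioxane at 90 °C gives the pinacol boronate F5. Suzuki coupling of F1 with F5 (Pd(PPh3)4, K2CO3, dioxane/H2O, 80 °C) gives the bis-MOM isoflavone F6, and HCl in MeOH at 40 °C frees hydroquinone 13. Compound 13 is then oxidised with Ag2O in CH2Cl2 to 14 and cyclised with CF3CO2H to 15.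

Step 9 (C-8 prenylation). The risk is O-alkylation in place of C-alkylation, giving a low yield. The fallback sets out from 16 and comes back at 17, and replaces the ambident alkylation by a sigmatropic shift. Compound 16 is alkylated at the acidic 7-OH with 3-chloro-3-methylbut-1-yne (K2CO3, KI, CuI, acetone, 50 °C) to give the 7-O-(2-methylbut-3-yn-2-yl) ether F7. Semihydrogenation (H2, Pd/CaCO3 poisoned with Pb(OAc)2, quinoline, EtOAc) gives the 7-O-(2-methylbut-3-en-2-yl) ether F8. Heating in N,N-diethylaniline at 130 °C brings about the aromatic Claisen rearrangement to C-8, the only free ortho position, and delivers 17.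

Step 2 (one-pot prenylation and cyclization). The risks are a second alkylation at C-5 giving a bis-chroman and incomplete conversion. The fallback sets out from 2 and comes back at 4, and replaces the acid Friedel–Crafts step by anionic C-alkylation. Compound 2 with prenyl bromide in 10% aqueous KOH at 0 °C gives the C-prenyl ketone 3, which is isolated. HCO2H at 25 °C, or p-TsOH·H2O in toluene at 80 °C, then closes the ring onto the ortho hydroxyl to give 4.

**Further compounds**
F1 | step 7 | 7-(benzyloxy)-3-iodochromen-4-one with the 2,2-dimethyldihydropyran fused at 5-O/C-6 | O=c1c(I)coc2cc(OCc3ccccc3)c3CCC(C)(C)Oc3c12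
F2 | step 7 | 2,2-dimethylchroman-5,8-diol | CC1(C)CCc2c(O)ccc(O)c2O1
F3 | step 7 | 5,8-bis(methoxymethoxy)-2,2-dimethylchroman | COCOc1ccc(OCOC)c2CCC(C)(C)Oc12
F4 | step 7 | 6-bromo-5,8-bis(methoxymethoxy)-2,2-dimethylchroman | COCOc1cc(Br)c(OCOC)c2CCC(C)(C)Oc12
F5 | step 7 | 2-[5,8-bis(methoxymethoxy)-2,2-dimethylchroman-6-yl]-4,4,5,5-tetramethyl-1,3,2-dioxaborolane | COCOc1cc(B3OC(C)(C)C(C)(C)O3)c(OCOC)c2CCC(C)(C)Oc12
F6 | step 7 | 2',5'-bis(methoxymethyl) ether of 13 | O=c1c(-c2cc(OCOC)c3OC(C)(C)CCc3c2OCOC)coc2cc(OCc3ccccc3)c3CCC(C)(C)Oc3c12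
F7 | step 9 | 7-O-(2-methylbut-3-yn-2-yl) ether of 16 | O=c1c2c3cc(O)c4OC(C)(C)CCc4c3oc2oc2cc(OC(C)(C)C#C)c3CCC(C)(C)Oc3c12
F8 | step 9 | 7-O-(2-methylbut-3-en-2-yl) ether of 16 | O=c1c2c3cc(O)c4OC(C)(C)CCc4c3oc2oc2cc(OC(C)(C)C=C)c3CCC(C)(C)Oc3c12
F0 | step 2 | none | none
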